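**Retrosynthetic overview**
1. The (E)-enal comes from the allylic alcohol, which comes from the cinnamate, then the aryl aldehyde, then a silyl-protected benzylic alcohol (Horner–Wadsworth–Emmons, iBu2AlH, MnO2).
2. The dioxane ring is the only ring made and is closed after the acyclic stereocentres are in place. It is closed by intramolecular Pd-catalysed aryl C–O coupling of a threo (1R,2R) bromo alcohol, with retention at both stereocentres.
3. The C-methyl group comes from CH2OH, which comes from the acyl oxazolidinone (LiBH4; TsCl; LiEt3BH).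
4. The key C–C bond (ArCH(OH)–CH(OAr)) is made by an Evans boron syn-aldol of an (S)-4-benzyl-3-(aryloxyacetyl)oxazolidinone with 3,4,5-trimethoxybenzaldehyde, which sets both stereocentres.
5. The aryloxyacetyl fragment comes from 5-bromovanillin and ethyl bromoacetate; both benzene rings are bought.

Assumption: the SMILES is read as the trans (2R,3R) isomer, numbered with O1 on the ring carbon next to the methoxy-bearing carbon, so that methyl is on C2, aryl on C3 and the side chain on C6. TBS = tert-butyldimethylsilyl.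

**Step 1**
Reactants: 1 5-bromovanillin (3-bromo-4-hydroxy-5-methoxybenzaldehyde); 2 ethyl bromoacetate
Product: 3 ethyl 2-(2-bromo-4-formyl-6-methoxyphenoxy)acetate
Conditions: K2CO3, DMF, 60 °C
Reagents that add atoms: none
Why: Williamson ether synthesis (SN2); the acidic hindered phenoxide displaces bromide from the activated α-halo ester, and the non-enolisable aldehyde is inert to carbonate.

**Step 2**
Reactants: 3 ethyl 2-(2-bromo-4-formyl-6-methoxyphenoxy)acetate
Product: 4 ethyl 2-[2-bromo-4-(hydroxymethyl)-6-methoxyphenoxy]acetate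
Conditions: NaBH4 (0.5 equiv), EtOH/THF, 0 °C, 20 min
Reagents that add atoms: none
Why: Chemoselective borohydride reduction; the aryl aldehyde reduces within minutes at 0 °C while the ethyl ester (kept in EtOH to avoid transesterification) and the aryl bromide are untouched.

**Step 3**
Reactants: 4 ethyl 2-[2-bromo-4-(hydroxymethyl)-6-methoxyphenoxy]acetate
Product: 5 ethyl 2-{2-bromo-4-[(TBS-oxy)methyl]-6-methoxyphenoxy}acetate
Conditions: TBSCl, imidazole, CH2Cl2, rt
Reagents that add atoms: tert-butyldimethylsilyl chloride, CC(C)(C)[Si](C)(C)Cl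
Why: Standard imidazole-mediated silylation of a primary benzylic alcohol, masking the future aldehyde carbon through the enolate, hydride and coupling steps.

**Step 4**
Reactants: 5 ethyl 2-{2-bromo-4-[(TBS-oxy)methyl]-6-methoxyphenoxy}acetate
Product: 6 2-{2-bromo-4-[(TBS-oxy)methyl]-6-methoxyphenoxy}acetic acid
Conditions: LiOH·H2O, THF/H2O, 0 °C to rt; then 1 M HCl to pH 4, 0 °C
Reagents that add atoms: lithium hydroxide, [Li+].[OH-]
Why: Saponification (acyl substitution by hydroxide) of an unhindered α-aryloxy ester is fast, and the primary TBS ether survives aqueous base and a brief cold adjustment to pH 4.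

**Step 5**
Reactants: 6 2-{2-bromo-4-[(TBS-oxy)methyl]-6-methoxyphenoxy}acetic acid; 7 (S)-4-benzyl-1,3-oxazolidin-2-one
Product: 9 (4S)-4-benzyl-3-(2-{2-bromo-4-[(TBS-oxy)methyl]-6-methoxyphenoxy}acetyl)-1,3-oxazolidin-2-one, via mixed pivalic anhydride 8 (not isolated)
Conditions: t-BuCOCl, Et3N, THF, −20 °C; then LiCl, 7, −20 °C to rt
Reagents that add atoms: none
Why: N-acylation through a mixed anhydride; the LiCl/Et3N-activated oxazolidinone attacks the less hindered aryloxyacetyl carbonyl, which avoids strong base and leaves the aryl bromide and silyl ether intact.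

**Step 6 (key C–C bond)**
Reactants: 9 (4S)-4-benzyl-3-(2-{2-bromo-4-[(TBS-oxy)methyl]-6-methoxyphenoxy}acetyl)-1,3-oxazolidin-2-one; 10 3,4,5-trimethoxybenzaldehyde
Product: 13 (4S)-4-benzyl-3-[(2S,3R)-2-{2-bromo-4-[(TBS-oxy)methyl]-6-methoxyphenoxy}-3-hydroxy-3-(3,4,5-trimethoxyphenyl)propanoyl]-1,3-oxazolidin-2-one, via dibutylboron Z-enolate 11 (not isolated), via dibutylboron aldolate 12 (not isolated)
Conditions: Bu2BOTf, iPr2NEt, CH2Cl2, −78 to 0 °C; then 10, −78 to 0 °C; then pH 7 buffer, MeOH, 30% H2O2, 0 °C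
Reagents that add atoms: none
Why: Evans boron syn-aldol; the Z-configured glycolate-type boron enolate reacts through a closed Zimmerman–Traxler chair with the auxiliary carbonyl dipole opposed, so the aldehyde adds to the face away from the benzyl group, giving the 2,3-syn (2S,3R) adduct that corresponds to the threo (R,R) relationship of the target.

**Step 7**
Reactants: 13 the syn-aldol adduct
Product: 14 (1R,2R)-2-{2-bromo-4-[(TBS-oxy)methyl]-6-methoxyphenoxy}-1-(3,4,5-trimethoxyphenyl)propane-1,3-diol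
Conditions: LiBH4, MeOH (2 equiv), THF, 0 °C
Reagents that add atoms: none
Why: Reductive cleavage of the N-acyl oxazolidinone by borohydride at the exocyclic carbonyl gives the primary alcohol and recovers 7; low temperature suppresses retro-aldol, so both stereocentres are kept (the C2 descriptor changes from S to R only because of priorities).

**Step 8**
Reactants: 14 the (1R,2R)-1,3-diol
Product: 15 (2R,3R)-2-{2-bromo-4-[(TBS-oxy)methyl]-6-methoxyphenoxy}-3-hydroxy-3-(3,4,5-trimethoxyphenyl)propyl 4-methylbenzenesulfonate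
Conditions: TsCl (1.1 equiv), pyridine, CH2Cl2, 0 °C
Reagents that add atoms: p-toluenesulfonyl chloride, Cc1ccc(cc1)S(Cl)(=O)=O
Why: Selective sulfonylation; the primary alcohol reacts much faster than the hindered secondary benzylic alcohol at 0 °C with near-stoichiometric TsCl.

**Step 9**
Reactants: 15 the primary tosylate
Product: 16 (1R,2R)-2-{2-bromo-4-[(TBS-oxy)methyl]-6-methoxyphenoxy}-1-(3,4,5-trimethoxyphenyl)propan-1-ol
Conditions: LiEt3BH, THF, 0 °C to rt
Reagents that add atoms: none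
Why: SN2 hydride displacement of a primary tosylate by the very nucleophilic triethylborohydride turns CH2OTs into the C-methyl group faster than the lithium alkoxide can cyclise or fragment, and the aryl bromide, silyl ether and both stereocentres are unaffected.

**Step 10**
Reactants: 16 the threo (1R,2R) bromo alcohol
Product: 17 tert-butyl{[(2R,3R)-8-methoxy-2-methyl-3-(3,4,5-trimethoxyphenyl)-2,3-dihydro-1,4-benzodioxin-6-yl]methoxy}dimethylsilane (trans)
Conditions: Pd(OAc)2 (3 mol %), 2-(di-tert-butylphosphino)-1,1'-binaphthyl (4 mol %), Cs2CO3, toluene, 80 °C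
Reagents that add atoms: none
Why: Buchwald-type intramolecular C–O coupling; zerovalent palladium inserts into the aryl bromide, and alkoxide binding followed by reductive elimination (favoured over β-hydride elimination by the bulky ligand) closes the six-membered ring without breaking either C–O bond at a stereocentre, so threo (1R,2R) becomes trans (2R,3R).

**Step 11**
Reactants: 17 the TBS-protected benzodioxane
Product: 18 [(2R,3R)-8-methoxy-2-methyl-3-(3,4,5-trimethoxyphenyl)-2,3-dihydro-1,4-benzodioxin-6-yl]methanol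
Conditions: Bu4NF, THF, 0 °C to rt
Reagents that add atoms: none
Why: Fluoride-driven desilylation (strong Si–F bond) is specific for the silyl ether and leaves the aryl ethers and the benzodioxane untouched.

**Step 12**
Reactants: 18 the benzylic alcohol
Product: 19 (2R,3R)-8-methoxy-2-methyl-3-(3,4,5-trimethoxyphenyl)-2,3-dihydro-1,4-benzodioxine-6-carbaldehyde
Conditions: MnO2 (activated, excess), CH2Cl2, rt
Reagents that add atoms: none
Why: Heterogeneous MnO2 oxidation is selective for benzylic alcohols, stops at the aldehyde and is neutral, so the stereocentres cannot epimerise.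

**Step 13**
Reactants: 19 the aryl aldehyde; 20 triethyl phosphonoacetate
Product: 22 ethyl (2E)-3-[(2R,3R)-8-methoxy-2-methyl-3-(3,4,5-trimethoxyphenyl)-2,3-dihydro-1,4-benzodioxin-6-yl]prop-2-enoate, via sodium phosphonoacetate carbanion 21 (not isolated)
Conditions: NaH, THF, 0 °C to rt
Reagents that add atoms: none
Why: Horner–Wadsworth–Emmons olefination; the stabilised phosphonate carbanion with an aromatic aldehyde gives the E-alkene with high selectivity under thermodynamic control of the oxaphosphetane.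

**Step 14**
Reactants: 22 the E-cinnamate ester
Product: 23 (2E)-3-[(2R,3R)-8-methoxy-2-methyl-3-(3,4,5-trimethoxyphenyl)-2,3-dihydro-1,4-benzodioxin-6-yl]prop-2-en-1-ol
Conditions: iBu2AlH (2.5 equiv), CH2Cl2, −78 °C; aq. potassium sodium tartrate
Reagents that add atoms: none
Why: 1,2-Reduction of an α,β-unsaturated ester by iBu2AlH gives the allylic alcohol without conjugate reduction and without changing the alkene geometry.

**Step 15**
Reactants: 23 the E-allylic alcohol
Product: 24 (2E)-3-[(2R,3R)-8-methoxy-2-methyl-3-(3,4,5-trimethoxyphenyl)-2,3-dihydro-1,4-benzodioxin-6-yl]prop-2-enal (target)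
Conditions: MnO2 (activated, excess), CH2Cl2, rt
Reagents that add atoms: none
Why: Allylic oxidation with MnO2 gives the conjugated enal with no over-oxidation or E/Z isomerisation, delivering the target as the (2R,3R,E) isomer.

**Compound list**
1 | 5-bromovanillin (3-bromo-4-hydroxy-5-methoxybenzaldehyde) | COc1cc(C=O)cc(Br)c1O | starting material
2 | ethyl bromoacetate | BrCC(=O)OCC | starting material
3 | ethyl 2-(2-bromo-4-formyl-6-methoxyphenoxy)acetate | CCOC(=O)COc1c(Br)cc(C=O)cc1OC | intermediate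
4 | ethyl 2-[2-bromo-4-(hydroxymethyl)-6-methoxyphenoxy]acetate | CCOC(=O)COc1c(Br)cc(CO)cc1OC | intermediate
5 | ethyl 2-{2-bromo-4-[(TBS-oxy)methyl]-6-methoxyphenoxy}acetate | CCOC(=O)COc1c(Br)cc(CO[Si](C)(C)C(C)(C)C)cc1OC | intermediate
6 | 2-{2-bromo-4-[(TBS-oxy)methyl]-6-methoxyphenoxy}acetic acid | OC(=O)COc1c(Br)cc(CO[Si](C)(C)C(C)(C)C)cc1OC | intermediate
7 | (S)-4-benzyl-1,3-oxazolidin-2-one | O=C1OC[C@H](Cc2ccccc2)N1 | starting material
8 | mixed anhydride of 6 with pivalic acid | CC(C)(C)C(=O)OC(=O)COc1c(Br)cc(CO[Si](C)(C)C(C)(C)C)cc1OC | intermediate (not isolated)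
9 | (4S)-4-benzyl-3-(2-{2-bromo-4-[(TBS-oxy)methyl]-6-methoxyphenoxy}acetyl)-1,3-oxazolidin-2-one | O=C1OC[C@H](Cc2ccccc2)N1C(=O)COc3c(Br)cc(CO[Si](C)(C)C(C)(C)C)cc3OC | intermediate
10 | 3,4,5-trimethoxybenzaldehyde | COc1cc(C=O)cc(OC)c1OC | starting material
11 | dibutylboron Z-enolate of 9 | CCCCB(CCCC)O/C(=C\Oc1c(Br)cc(CO[Si](C)(C)C(C)(C)C)cc1OC)N2[C@@H](Cc3ccccc3)COC2=O | intermediate (not isolated)
12 | dibutylboron aldolate of 13 | O=C1OC[C@H](Cc2ccccc2)N1C(=O)[C@@H](Oc3c(Br)cc(CO[Si](C)(C)C(C)(C)C)cc3OC)[C@H](OB(CCCC)CCCC)c4cc(OC)c(OC)c(OC)c4 | intermediate (not isolated)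
13 | (4S)-4-benzyl-3-[(2S,3R)-2-{2-bromo-4-[(TBS-oxy)methyl]-6-methoxyphenoxy}-3-hydroxy-3-(3,4,5-trimethoxyphenyl)propanoyl]-1,3-oxazolidin-2-one | O=C1OC[C@H](Cc2ccccc2)N1C(=O)[C@@H](Oc3c(Br)cc(CO[Si](C)(C)C(C)(C)C)cc3OC)[C@H](O)c4cc(OC)c(OC)c(OC)c4 | intermediate
14 | (1R,2R)-2-{2-bromo-4-[(TBS-oxy)methyl]-6-methoxyphenoxy}-1-(3,4,5-trimethoxyphenyl)propane-1,3-diol | OC[C@@H](Oc1c(Br)cc(CO[Si](C)(C)C(C)(C)C)cc1OC)[C@H](O)c2cc(OC)c(OC)c(OC)c2 | intermediate
15 | (2R,3R)-2-{2-bromo-4-[(TBS-oxy)methyl]-6-methoxyphenoxy}-3-hydroxy-3-(3,4,5-trimethoxyphenyl)propyl 4-methylbenzenesulfonate | Cc1ccc(cc1)S(=O)(=O)OC[C@@H](Oc2c(Br)cc(CO[Si](C)(C)C(C)(C)C)cc2OC)[C@H](O)c3cc(OC)c(OC)c(OC)c3 | intermediate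
16 | (1R,2R)-2-{2-bromo-4-[(TBS-oxy)methyl]-6-methoxyphenoxy}-1-(3,4,5-trimethoxyphenyl)propan-1-ol | C[C@@H](Oc1c(Br)cc(CO[Si](C)(C)C(C)(C)C)cc1OC)[C@H](O)c2cc(OC)c(OC)c(OC)c2 | intermediate
17 | tert-butyl{[(2R,3R)-8-methoxy-2-methyl-3-(3,4,5-trimethoxyphenyl)-2,3-dihydro-1,4-benzodioxin-6-yl]methoxy}dimethylsilane | COc1cc([C@H]2Oc3cc(CO[Si](C)(C)C(C)(C)C)cc(OC)c3O[C@@H]2C)cc(OC)c1OC | intermediate
18 | [(2R,3R)-8-methoxy-2-methyl-3-(3,4,5-trimethoxyphenyl)-2,3-dihydro-1,4-benzodioxin-6-yl]methanol | COc1cc([C@H]2Oc3cc(CO)cc(OC)c3O[C@@H]2C)cc(OC)c1OC | intermediate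
19 | (2R,3R)-8-methoxy-2-methyl-3-(3,4,5-trimethoxyphenyl)-2,3-dihydro-1,4-benzodioxine-6-carbaldehyde | COc1cc([C@H]2Oc3cc(C=O)cc(OC)c3O[C@@H]2C)cc(OC)c1OC | intermediate
20 | triethyl phosphonoacetate | CCOC(=O)CP(=O)(OCC)OCC | starting material
21 | sodium salt of the triethyl phosphonoacetate carbanion | [Na+].CCOC(=O)[CH-]P(=O)(OCC)OCC | intermediate (not isolated)
22 | ethyl (2E)-3-[(2R,3R)-8-methoxy-2-methyl-3-(3,4,5-trimethoxyphenyl)-2,3-dihydro-1,4-benzodioxin-6-yl]prop-2-enoate | COc1cc([C@H]2Oc3cc(/C=C/C(=O)OCC)cc(OC)c3O[C@@H]2C)cc(OC)c1OC | intermediate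
23 | (2E)-3-[(2R,3R)-8-methoxy-2-methyl-3-(3,4,5-trimethoxyphenyl)-2,3-dihydro-1,4-benzodioxin-6-yl]prop-2-en-1-ol | COc1cc([C@H]2Oc3cc(/C=C/CO)cc(OC)c3O[C@@H]2C)cc(OC)c1OC | intermediate
24 | (2E)-3-[(2R,3R)-8-methoxy-2-methyl-3-(3,4,5-trimethoxyphenyl)-2,3-dihydro-1,4-benzodioxin-6-yl]prop-2-enal | COc1cc([C@H]2Oc3cc(/C=C/C=O)cc(OC)c3O[C@@H]2C)cc(OC)c1OC | target

**Step count and risks**
Total steps: 15. Longest linear sequence: 15 steps (1 to 24); compounds 2, 7, 10 and 20 are bought and enter directly.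

The three steps most likely to fail:

Step 6 (aldol with a hindered 2,6-disubstituted aryloxyacetyl imide; conversion and syn selectivity). The fallback sets out from acid 6 and changes both the auxiliary and the enolate metal. Acid 6 is coupled with (S)-4-benzyl-1,3-thiazolidine-2-thione (EDC hydrochloride, cat. DMAP, CH2Cl2) to give (4S)-4-benzyl-3-(2-{2-bromo-4-[(TBS-oxy)methyl]-6-methoxyphenoxy}acetyl)-1,3-thiazolidine-2-thione F1. Soft enolisation with TiCl4, iPr2NEt and N-methylpyrrolidinone in CH2Cl2 at −78 °C, then addition of 10, goes through the non-chelated chlorotitanium enolate. This gives the same-sense syn adduct, (4S)-4-benzyl-3-[(2S,3R)-2-{2-bromo-4-[(TBS-oxy)methyl]-6-methoxyphenoxy}-3-hydroxy-3-(3,4,5-trimethoxyphenyl)propanoyl]-1,3-thiazolidine-2-thione F2. NaBH4 in THF/EtOH at 0 °C removes the easily displaced thione auxiliary, and the route is rejoined at diol 14.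

Step 9 (the free hydroxyl becomes an alkoxide that can form an oxetane or fragment in competition with hydride displacement). The fallback sets out from tosylate 15 and blocks the hydroxyl first. TESOTf and 2,6-lutidine in CH2Cl2 at −78 °C give (2R,3R)-2-{2-bromo-4-[(TBS-oxy)methyl]-6-methoxyphenoxy}-3-(triethylsilyloxy)-3-(3,4,5-trimethoxyphenyl)propyl 4-methylbenzenesulfonate F3. LiEt3BH in THF at 0 °C then gives {[(1R,2R)-2-{2-bromo-4-[(TBS-oxy)methyl]-6-methoxyphenoxy}-1-(3,4,5-trimethoxyphenyl)propyl]oxy}triethylsilane F4. Pyridinium p-toluenesulfonate in MeOH at 0 °C removes the more labile secondary triethylsilyl ether selectively while the primary TBS ether stays, and the route is rejoined at alcohol 16.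

Step 10 (β-hydride elimination from the secondary benzylic palladium alkoxide would give the aryl ketone and the debrominated arene). The fallback sets out from bromo alcohol 16 and forms the other ring C–O bond instead. Miyaura borylation (PdCl2(dppf), bis(pinacolato)diboron, KOAc, dioxane, 85 °C) gives (1R,2R)-2-{4-[(TBS-oxy)methyl]-2-methoxy-6-(4,4,5,5-tetramethyl-1,3,2-dioxaborolan-2-yl)phenoxy}-1-(3,4,5-trimethoxyphenyl)propan-1-ol F5. Oxidation with NaBO3·4H2O in THF/H2O gives 5-[(TBS-oxy)methyl]-2-{[(1R,2R)-1-hydroxy-1-(3,4,5-trimethoxyphenyl)propan-2-yl]oxy}-3-methoxyphenol F6. Catalytic camphorsulfonic acid in toluene at 40 °C (or BF3·OEt2 in CH2Cl2 at −20 °C) ionises the trimethoxybenzylic alcohol, and the neighbouring phenol captures the cation under thermodynamic control to give the trans ring. The methyl-bearing stereocentre is not involved and keeps the enantiopurity, and the route is rejoined at benzodioxane 17.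

**Further compounds**
F1 | step 6 | (4S)-4-benzyl-3-(2-{2-bromo-4-[(TBS-oxy)methyl]-6-methoxyphenoxy}acetyl)-1,3-thiazolidine-2-thione | S=C1SC[C@H](Cc2ccccc2)N1C(=O)COc3c(Br)cc(CO[Si](C)(C)C(C)(C)C)cc3OC
F2 | step 6 | (4S)-4-benzyl-3-[(2S,3R)-2-{2-bromo-4-[(TBS-oxy)methyl]-6-methoxyphenoxy}-3-hydroxy-3-(3,4,5-trimethoxyphenyl)propanoyl]-1,3-thiazolidine-2-thione | S=C1SC[C@H](Cc2ccccc2)N1C(=O)[C@@H](Oc3c(Br)cc(CO[Si](C)(C)C(C)(C)C)cc3OC)[C@H](O)c4cc(OC)c(OC)c(OC)c4
F3 | step 9 | (2R,3R)-2-{2-bromo-4-[(TBS-oxy)methyl]-6-methoxyphenoxy}-3-(triethylsilyloxy)-3-(3,4,5-trimethoxyphenyl)propyl 4-methylbenzenesulfonate | Cc1ccc(cc1)S(=O)(=O)OC[C@@H](Oc2c(Br)cc(CO[Si](C)(C)C(C)(C)C)cc2OC)[C@H](O[Si](CC)(CC)CC)c3cc(OC)c(OC)c(OC)c3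
F4 | step 9 | {[(1R,2R)-2-{2-bromo-4-[(TBS-oxy)methyl]-6-methoxyphenoxy}-1-(3,4,5-trimethoxyphenyl)propyl]oxy}triethylsilane | C[C@@H](Oc1c(Br)cc(CO[Si](C)(C)C(C)(C)C)cc1OC)[C@H](O[Si](CC)(CC)CC)c2cc(OC)c(OC)c(OC)c2
F5 | step 10 | (1R,2R)-2-{4-[(TBS-oxy)methyl]-2-methoxy-6-(4,4,5,5-tetramethyl-1,3,2-dioxaborolan-2-yl)phenoxy}-1-(3,4,5-trimethoxyphenyl)propan-1-ol | C[C@@H](Oc1c(B2OC(C)(C)C(C)(C)O2)cc(CO[Si](C)(C)C(C)(C)C)cc1OC)[C@H](O)c3cc(OC)c(OC)c(OC)c3
F6 | step 10 | 5-[(TBS-oxy)methyl]-2-{[(1R,2R)-1-hydroxy-1-(3,4,5-trimethoxyphenyl)propan-2-yl]oxy}-3-methoxyphenol | C[C@@H](Oc1c(O)cc(CO[Si](C)(C)C(C)(C)C)cc1OC)[C@H](O)c2cc(OC)c(OC)c(OC)c2
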